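## Retrosynthetic overview

1. Ring B is attached last: rhodium-catalysed asymmetric 1,4-addition of an arylboronic acid to chromone 18 sets C2, so ring C is first made as a pyranone; desilylation then gives the target.
2. Ring C comes from the ring A acetophenone 16, made by MOM-directed ortho-lithiation/acetylation of 14, then enaminone formation and acid closure.
3. The isopropenyl group and the tertiary carbinol are both carried as carboxyl carbons: lactone C=O → Weinreb amide → acetyl → C=CH2, and CO2Me → CMe2OH, using one MeMgBr treatment and one Wittig reaction.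
4. Key disconnection: the ArCH2–CH bond between the methylene on C8 and the side-chain stereocentre, made by a carbene-catalysed enantioselective [4+2] annulation of o-quinone methide 9 with the azolium enolate from acyl imidazole 8. The enabling feature is that C8 of ring A bears the side-chain CH2 and is ortho to the oxygen on C7, so O7–C7–C8–CH2 is a latent o-quinone methide; the stereocentre is α to the isopropenyl carbon, which at the acyl level closes with O7 to a temporary six-membered lactone (O7, C7, C8, CH2, CH, C=O).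
5. Ring order: ring A is bought; temporary lactone ring (formed in step 6, opened in step 7); ring C (step 12); ring B attached (step 15).

Key step: step 6

Assumption: the sense of asymmetric induction of the triazolium precatalyst (step 6) and of the bisphosphine ligand (step 15) is taken from the closest analogues; if a model reaction shows the opposite sense, the antipode is used with everything else unchanged.

## Route

Step 1
Reactants: 1 2,4,6-trihydroxybenzaldehyde
Product: 2 2,6-dihydroxy-4-methoxybenzaldehyde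
Conditions: MeI (1.05 equiv), K2CO3 (1.0 equiv), acetone, 0 °C → rt
Reagents that add atoms: iodomethane (CI)
Why: Williamson etherification under one equivalent of weak base: the 4-hydroxyl, para to the formyl group and not hydrogen-bonded to it, is the most acidic and most nucleophilic of the three, so it is methylated in preference to the two chelated ortho-hydroxyls.

Step 2
Reactants: 2 2,6-dihydroxy-4-methoxybenzaldehyde
Product: 3 2-hydroxy-4-methoxy-6-(methoxymethoxy)benzaldehyde
Conditions: MOMCl (1.1 equiv), i-Pr2NEt, CH2Cl2, 0 °C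
Reagents that add atoms: chloromethyl methyl ether (COCCl)
Why: O-Alkylation with MOMCl: only one ortho-hydroxyl of 2 can chelate the formyl oxygen at a time, the other reacts, and the hydroxyl left in 3 is then firmly chelated and much less nucleophilic, which is the usual basis for mono-protection of 2,6-dihydroxyaryl carbonyl compounds.

Step 3
Reactants: 3 2-hydroxy-4-methoxy-6-(methoxymethoxy)benzaldehyde
Product: 4 2-{[tert-butyl(dimethyl)silyl]oxy}-4-methoxy-6-(methoxymethoxy)benzaldehyde
Conditions: TBSCl, imidazole, DMF, rt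
Reagents that add atoms: tert-butyl(chloro)dimethylsilane (CC(C)(C)[Si](C)(C)Cl)
Why: Silylation of the chelated phenol with TBSCl/imidazole in DMF installs the fluoride-labile trigger for the later quinone methide release; the MOM acetal and the aldehyde are inert.

Step 4
Reactants: 4 2-{[tert-butyl(dimethyl)silyl]oxy}-4-methoxy-6-(methoxymethoxy)benzaldehyde
Product: 6 [2-{[tert-butyl(dimethyl)silyl]oxy}-4-methoxy-6-(methoxymethoxy)phenyl]methyl acetate, via benzyl alcohol 5 (not isolated)
Conditions: i-Bu2AlH, CH2Cl2, −78 °C; then Ac2O, pyridine, 4-(dimethylamino)pyridine (cat.), −78 → 0 °C; aqueous potassium sodium tartrate work-up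
Reagents that add atoms: acetic anhydride (CC(=O)OC(C)=O)
Why: One-pot reductive acetylation: i-Bu2AlH reduces the aldehyde at −78 °C and the aluminium alkoxide is acetylated in situ, so the free benzylic alkoxide next to the aryl silyl ether (silyl migration, premature quinone methide formation) is never present.

Step 5
Reactants: 7 5-methoxy-5-oxopentanoic acid (monomethyl glutarate)
Product: 8 methyl 5-(1H-imidazol-1-yl)-5-oxopentanoate
Conditions: CDI, THF, rt; used crude
Reagents that add atoms: 1,1'-carbonyldiimidazole (O=C(n1ccnc1)n1ccnc1)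
Why: Activation of the carboxylic acid with CDI gives the acyl imidazole (driven by loss of CO2), the acyl donor used for azolium enolate generation; the methyl ester does not react.

Step 6
Reactants: 6 [2-{[tert-butyl(dimethyl)silyl]oxy}-4-methoxy-6-(methoxymethoxy)phenyl]methyl acetate; 8 methyl 5-(1H-imidazol-1-yl)-5-oxopentanoate
Product: 10 methyl 3-[(3R)-7-methoxy-5-(methoxymethoxy)-2-oxo-3,4-dihydro-2H-chromen-3-yl]propanoate, via o-quinone methide 9 (not isolated)
Conditions: 8 (1.5 equiv), (5aS,10bR)-2-(2,4,6-trimethylphenyl)-5a,10b-dihydro-4H,6H-indeno[2,1-b][1,2,4]triazolo[4,3-d][1,4]oxazin-2-ium tetrafluoroborate (20 mol %), CsF (2 equiv), 18-crown-6 (2 equiv), THF, −20 °C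
Reagents that add atoms: none
Why: Fluoride cleaves the aryl silyl ether of 6 and the phenoxide expels acetate to give the electron-rich o-quinone methide 9 at low stationary concentration, while the triazolylidene carbene is acylated by 8 and the acyl azolium is deprotonated to its (Z)-azolium enolate; conjugate addition of the enolate α-carbon to the exocyclic CH2 of 9 forms the ArCH2–CH bond and the resulting phenoxide is acylated by the azolium, which releases the carbene. The closest known reaction type is the carbene-catalysed enantioselective formal [4+2] annulation of fluoride-generated o-quinone methides with acyl imidazoles to 3-substituted 3,4-dihydrocoumarins. The lactone ring closes stepwise, by intermolecular Michael addition followed by 6-exo-trig O-acylation (addition–elimination at the acyl azolium carbon). The new stereocentre (C3 of the lactone, the later side-chain centre) is set by catalyst control, the fused aminoindane backbone shielding one face of the enolate so that 9 adds to the open face. The step needs chemoselectivity for the enolate over imidazole, fluoride and self-condensation of 9, which the fluoride-gated slow release and the donor substituents of 9 (a vinylogous ester) secure, and regioselectivity between the two oxygens flanking the benzylic carbon, which is fixed because only the silylated oxygen can become the quinone methide oxygen while the other is blocked as the MOM ether; the remote methyl ester is not enolised because only the acyl azolium acidifies its α-CH2.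

Step 7
Reactants: 10 methyl 3-[(3R)-7-methoxy-5-(methoxymethoxy)-2-oxo-3,4-dihydro-2H-chromen-3-yl]propanoate
Product: 11 methyl (4R)-4-{[2-hydroxy-4-methoxy-6-(methoxymethoxy)phenyl]methyl}-5-[methoxy(methyl)amino]-5-oxopentanoate
Conditions: MeNH(OMe)·HCl, AlMe3, CH2Cl2, 0 °C; aqueous potassium sodium tartrate work-up
Reagents that add atoms: N,O-dimethylhydroxylamine hydrochloride (CNOC.Cl)
Why: Weinreb amide formation by aminolysis with the aluminium amide from AlMe3: the aryl ester of the lactone is far more electrophilic than the methyl ester and opens at 0 °C, and the conditions are not basic enough to epimerise the α-stereocentre.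

Step 8
Reactants: 11 methyl (4R)-4-{[2-hydroxy-4-methoxy-6-(methoxymethoxy)phenyl]methyl}-5-[methoxy(methyl)amino]-5-oxopentanoate
Product: 12 methyl (4R)-5-[methoxy(methyl)amino]-4-{[4-methoxy-2-(methoxymethoxy)-6-{[tri(propan-2-yl)silyl]oxy}phenyl]methyl}-5-oxopentanoate
Conditions: TIPSOTf, 2,6-lutidine, CH2Cl2, 0 °C
Reagents that add atoms: tri(propan-2-yl)silyl trifluoromethanesulfonate (CC(C)[Si](C(C)C)(C(C)C)OS(=O)(=O)C(F)(F)F)
Why: Silylation of the liberated phenol with TIPSOTf/2,6-lutidine prevents relactonisation onto the Weinreb amide in the next step and installs the group that later protects the 7-hydroxyl against n-BuLi and the rhodium step.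

Step 9
Reactants: 12 methyl (4R)-5-[methoxy(methyl)amino]-4-{[4-methoxy-2-(methoxymethoxy)-6-{[tri(propan-2-yl)silyl]oxy}phenyl]methyl}-5-oxopentanoate
Product: 13 (3R)-6-hydroxy-3-{[4-methoxy-2-(methoxymethoxy)-6-{[tri(propan-2-yl)silyl]oxy}phenyl]methyl}-6-methylheptan-2-one
Conditions: MeMgBr (5 equiv), THF, −20 → 0 °C; aq. NH4Cl
Reagents that add atoms: methylmagnesium bromide (C[Mg]Br)
Why: Grignard addition: one MeMgBr converts the Weinreb amide into the methyl ketone through the chelated tetrahedral intermediate that collapses only on quench, two convert the methyl ester into the tertiary carbinol, and the α-stereocentre is therefore never exposed to base as a ketone.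

Step 10
Reactants: 13 (3R)-6-hydroxy-3-{[4-methoxy-2-(methoxymethoxy)-6-{[tri(propan-2-yl)silyl]oxy}phenyl]methyl}-6-methylheptan-2-one
Product: 14 (5R)-5-{[4-methoxy-2-(methoxymethoxy)-6-{[tri(propan-2-yl)silyl]oxy}phenyl]methyl}-2,6-dimethylhept-6-en-2-ol
Conditions: Ph3PCH3Br, KOt-Bu, THF, 0 °C → rt
Reagents that add atoms: methyltriphenylphosphonium bromide (C[P+](c1ccccc1)(c1ccccc1)c1ccccc1.[Br-])
Why: Wittig methylenation of the methyl ketone gives the isopropenyl group; the unstabilised ylide adds to the unhindered acetyl carbonyl faster than it enolises the α-branched side, so the stereocentre is retained, and the tertiary alcohol merely consumes one equivalent of ylide as its alkoxide.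

Step 11
Reactants: 14 (5R)-5-{[4-methoxy-2-(methoxymethoxy)-6-{[tri(propan-2-yl)silyl]oxy}phenyl]methyl}-2,6-dimethylhept-6-en-2-ol
Product: 16 1-{3-[(2R)-5-hydroxy-5-methyl-2-(prop-1-en-2-yl)hexyl]-6-methoxy-2-(methoxymethoxy)-4-{[tri(propan-2-yl)silyl]oxy}phenyl}ethan-1-one, via aryllithium 15 (not isolated)
Conditions: n-BuLi (2.4 equiv), THF, 0 °C; then MeC(O)N(OMe)Me, −78 → 0 °C; H2O
Reagents that add atoms: N-methoxy-N-methylacetamide (CC(=O)N(C)OC)
Why: Directed ortho-metalation: n-BuLi first forms the lithium alkoxide and then lithiates the ring position flanked by the chelating OMOM group and the OMe group (the position next to the bulky silyl ether lacks a coordinating group), and the aryllithium is acylated by the Weinreb acetamide without over-addition.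

Step 12
Reactants: 16 1-{3-[(2R)-5-hydroxy-5-methyl-2-(prop-1-en-2-yl)hexyl]-6-methoxy-2-(methoxymethoxy)-4-{[tri(propan-2-yl)silyl]oxy}phenyl}ethan-1-one
Product: 18 8-[(2R)-5-hydroxy-5-methyl-2-(prop-1-en-2-yl)hexyl]-5-methoxy-7-{[tri(propan-2-yl)silyl]oxy}-4H-chromen-4-one, via enaminone 17 (not isolated)
Conditions: Me2NCH(OMe)2, toluene, 100 °C; evaporate; then HCl (1 M in MeOH, 3 equiv), CH2Cl2, 0 °C → rt
Reagents that add atoms: N,N-dimethylformamide dimethyl acetal (COC(OC)N(C)C)
Why: Enaminone condensation of the methyl ketone with DMF-DMA and then acid: the MOM ether ortho to the carbonyl is cleaved and the freed phenol adds to the protonated enaminone β-carbon with loss of dimethylamine (6-endo-trig addition–elimination), closing the pyranone ring C, while the aryl TIPS ether is acid-stable and short, cold exposure spares the isopropenyl group and the tertiary alcohol.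

Step 13
Reactants: 19 4-bromo-3-methoxyphenol
Product: 20 (4-bromo-3-methoxyphenoxy)tri(propan-2-yl)silane
Conditions: TIPSCl, imidazole, DMF, rt
Reagents that add atoms: chlorotri(propan-2-yl)silane (CC(C)[Si](Cl)(C(C)C)C(C)C)
Why: Silylation of the phenol with TIPSCl/imidazole protects it for the lithiation and makes the final deprotection a single fluoride step.

Step 14
Reactants: 20 (4-bromo-3-methoxyphenoxy)tri(propan-2-yl)silane
Product: 22 [2-methoxy-4-{[tri(propan-2-yl)silyl]oxy}phenyl]boronic acid, via aryllithium 21 (not isolated)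
Conditions: n-BuLi, THF, −78 °C; B(Oi-Pr)3, −78 °C → rt; 1 M HCl (brief)
Reagents that add atoms: triisopropyl borate (CC(C)OB(OC(C)C)OC(C)C); water (O)
Why: Bromine–lithium exchange at −78 °C followed by borylation with B(Oi-Pr)3 and mild acidic hydrolysis gives the arylboronic acid; the aryl silyl ether tolerates both the aryllithium and the brief acid.

Step 15
Reactants: 18 8-[(2R)-5-hydroxy-5-methyl-2-(prop-1-en-2-yl)hexyl]-5-methoxy-7-{[tri(propan-2-yl)silyl]oxy}-4H-chromen-4-one; 22 [2-methoxy-4-{[tri(propan-2-yl)silyl]oxy}phenyl]boronic acid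
Product: 23 (2S)-8-[(2R)-5-hydroxy-5-methyl-2-(prop-1-en-2-yl)hexyl]-5-methoxy-2-(2-methoxy-4-{[tri(propan-2-yl)silyl]oxy}phenyl)-7-{[tri(propan-2-yl)silyl]oxy}-2,3-dihydro-4H-chromen-4-one
Conditions: 22 (3 equiv), [Rh(OH)(cod)]2 (2.5 mol %; cod = cycloocta-1,5-diene), (S)-2,2'-bis[bis(3,4,5-trifluorophenyl)phosphino]-6,6'-dimethoxy-1,1'-biphenyl (5.5 mol %), CH2Cl2/H2O, 25 °C
Reagents that add atoms: none
Why: Rhodium-catalysed asymmetric 1,4-addition of an arylboronic acid to a chromone (Hayashi–Miyaura reaction): transmetalation to the hydroxo-rhodium bisphosphine complex, enantioface-selective insertion of the chromone C2=C3 bond into the Rh–aryl bond and hydrolysis of the oxa-π-allyl rhodium species set C2 as (S) under ligand control, independently of the remote side-chain stereocentre, and CH2Cl2/H2O at room temperature without added base avoids 1,2-addition and retro-oxa-Michael opening.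

Step 16
Reactants: 23 (2S)-8-[(2R)-5-hydroxy-5-methyl-2-(prop-1-en-2-yl)hexyl]-5-methoxy-2-(2-methoxy-4-{[tri(propan-2-yl)silyl]oxy}phenyl)-7-{[tri(propan-2-yl)silyl]oxy}-2,3-dihydro-4H-chromen-4-one
Product: 24 (2S)-7-hydroxy-2-(4-hydroxy-2-methoxyphenyl)-8-[(2R)-5-hydroxy-5-methyl-2-(prop-1-en-2-yl)hexyl]-5-methoxy-2,3-dihydro-4H-chromen-4-one
Conditions: n-Bu4NF (2.5 equiv), AcOH (2.5 equiv), THF, 0 °C
Reagents that add atoms: none
Why: Fluoride cleavage of both aryl silyl ethers with n-Bu4NF buffered by acetic acid keeps the medium near neutral, so neither the base-labile C2 centre (retro-oxa-Michael ring opening) nor the acid-sensitive pair of the 7-hydroxyl and the isopropenyl group is put at risk.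

## Compound list

1 | 2,4,6-trihydroxybenzaldehyde | O=Cc1c(O)cc(O)cc1O | starting material
2 | 2,6-dihydroxy-4-methoxybenzaldehyde | O=Cc1c(O)cc(OC)cc1O | intermediate
3 | 2-hydroxy-4-methoxy-6-(methoxymethoxy)benzaldehyde | O=Cc1c(O)cc(OC)cc1OCOC | intermediate
4 | 2-{[tert-butyl(dimethyl)silyl]oxy}-4-methoxy-6-(methoxymethoxy)benzaldehyde | O=Cc1c(O[Si](C)(C)C(C)(C)C)cc(OC)cc1OCOC | intermediate
5 | [2-{[tert-butyl(dimethyl)silyl]oxy}-4-methoxy-6-(methoxymethoxy)phenyl]methanol (in the flask as its diisobutylaluminium alkoxide) | OCc1c(O[Si](C)(C)C(C)(C)C)cc(OC)cc1OCOC | intermediate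
6 | [2-{[tert-butyl(dimethyl)silyl]oxy}-4-methoxy-6-(methoxymethoxy)phenyl]methyl acetate | CC(=O)OCc1c(O[Si](C)(C)C(C)(C)C)cc(OC)cc1OCOC | intermediate
7 | 5-methoxy-5-oxopentanoic acid (monomethyl glutarate) | COC(=O)CCCC(=O)O | starting material
8 | methyl 5-(1H-imidazol-1-yl)-5-oxopentanoate | COC(=O)CCCC(=O)n1ccnc1 | intermediate
9 | 3-methoxy-5-(methoxymethoxy)-6-methylidenecyclohexa-2,4-dien-1-one (o-quinone methide) | C=C1C(=O)C=C(OC)C=C1OCOC | intermediate
10 | methyl 3-[(3R)-7-methoxy-5-(methoxymethoxy)-2-oxo-3,4-dihydro-2H-chromen-3-yl]propanoate | O=C1[C@H](CCC(=O)OC)Cc2c(O1)cc(OC)cc2OCOC | intermediate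
11 | methyl (4R)-4-{[2-hydroxy-4-methoxy-6-(methoxymethoxy)phenyl]methyl}-5-[methoxy(methyl)amino]-5-oxopentanoate | CON(C)C(=O)[C@H](CCC(=O)OC)Cc1c(O)cc(OC)cc1OCOC | intermediate
12 | methyl (4R)-5-[methoxy(methyl)amino]-4-{[4-methoxy-2-(methoxymethoxy)-6-{[tri(propan-2-yl)silyl]oxy}phenyl]methyl}-5-oxopentanoate | CON(C)C(=O)[C@H](CCC(=O)OC)Cc1c(O[Si](C(C)C)(C(C)C)C(C)C)cc(OC)cc1OCOC | intermediate
13 | (3R)-6-hydroxy-3-{[4-methoxy-2-(methoxymethoxy)-6-{[tri(propan-2-yl)silyl]oxy}phenyl]methyl}-6-methylheptan-2-one | CC(=O)[C@H](CCC(C)(C)O)Cc1c(O[Si](C(C)C)(C(C)C)C(C)C)cc(OC)cc1OCOC | intermediate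
14 | (5R)-5-{[4-methoxy-2-(methoxymethoxy)-6-{[tri(propan-2-yl)silyl]oxy}phenyl]methyl}-2,6-dimethylhept-6-en-2-ol | C=C(C)[C@H](CCC(C)(C)O)Cc1c(O[Si](C(C)C)(C(C)C)C(C)C)cc(OC)cc1OCOC | intermediate
15 | lithium (5R)-5-{[3-lithio-4-methoxy-2-(methoxymethoxy)-6-{[tri(propan-2-yl)silyl]oxy}phenyl]methyl}-2,6-dimethylhept-6-en-2-olate (aryllithium) | C=C(C)[C@H](CCC(C)(C)O[Li])Cc1c(O[Si](C(C)C)(C(C)C)C(C)C)cc(OC)c([Li])c1OCOC | intermediate
16 | 1-{3-[(2R)-5-hydroxy-5-methyl-2-(prop-1-en-2-yl)hexyl]-6-methoxy-2-(methoxymethoxy)-4-{[tri(propan-2-yl)silyl]oxy}phenyl}ethan-1-one | C=C(C)[C@H](CCC(C)(C)O)Cc1c(O[Si](C(C)C)(C(C)C)C(C)C)cc(OC)c(C(C)=O)c1OCOC | intermediate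
17 | (2E)-3-(dimethylamino)-1-{3-[(2R)-5-hydroxy-5-methyl-2-(prop-1-en-2-yl)hexyl]-6-methoxy-2-(methoxymethoxy)-4-{[tri(propan-2-yl)silyl]oxy}phenyl}prop-2-en-1-one (enaminone) | C=C(C)[C@H](CCC(C)(C)O)Cc1c(O[Si](C(C)C)(C(C)C)C(C)C)cc(OC)c(C(=O)/C=C/N(C)C)c1OCOC | intermediate
18 | 8-[(2R)-5-hydroxy-5-methyl-2-(prop-1-en-2-yl)hexyl]-5-methoxy-7-{[tri(propan-2-yl)silyl]oxy}-4H-chromen-4-one | C=C(C)[C@H](CCC(C)(C)O)Cc1c(O[Si](C(C)C)(C(C)C)C(C)C)cc(OC)c2c1occc2=O | intermediate
19 | 4-bromo-3-methoxyphenol | COc1cc(O)ccc1Br | starting material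
20 | (4-bromo-3-methoxyphenoxy)tri(propan-2-yl)silane | COc1cc(O[Si](C(C)C)(C(C)C)C(C)C)ccc1Br | intermediate
21 | [2-methoxy-4-{[tri(propan-2-yl)silyl]oxy}phenyl]lithium | COc1cc(O[Si](C(C)C)(C(C)C)C(C)C)ccc1[Li] | intermediate
22 | [2-methoxy-4-{[tri(propan-2-yl)silyl]oxy}phenyl]boronic acid | COc1cc(O[Si](C(C)C)(C(C)C)C(C)C)ccc1B(O)O | intermediate
23 | (2S)-8-[(2R)-5-hydroxy-5-methyl-2-(prop-1-en-2-yl)hexyl]-5-methoxy-2-(2-methoxy-4-{[tri(propan-2-yl)silyl]oxy}phenyl)-7-{[tri(propan-2-yl)silyl]oxy}-2,3-dihydro-4H-chromen-4-one | C=C(C)[C@H](CCC(C)(C)O)Cc1c(O[Si](C(C)C)(C(C)C)C(C)C)cc(OC)c2c1O[C@H](c1ccc(O[Si](C(C)C)(C(C)C)C(C)C)cc1OC)CC2=O | intermediate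
24 | (2S)-7-hydroxy-2-(4-hydroxy-2-methoxyphenyl)-8-[(2R)-5-hydroxy-5-methyl-2-(prop-1-en-2-yl)hexyl]-5-methoxy-2,3-dihydro-4H-chromen-4-one | C=C(C)[C@H](CCC(C)(C)O)Cc1c(O)cc(OC)c2c1O[C@H](c1ccc(O)cc1OC)CC2=O | target

## Step count and risks

Total step count: 16. Longest linear sequence: 13 steps (steps 1–4, 6–12, 15, 16).

The three steps most likely to fail:

**Step 6.** What may go wrong: insufficient facial discrimination by the carbene catalyst for a flexible alkyl-substituted enolate adding to an unsubstituted methide, epimerisation of the lactone α-centre by fluoride or imidazole, or self-condensation of the quinone methide outrunning the annulation. The fallback is an auxiliary-controlled enolate alkylation (Evans alkylation). It sets out from aldehyde 4, which is reduced with NaBH4 (MeOH, 0 °C) to benzyl alcohol 5, now isolated. Alcohol 5 is converted with PPh3/N-chlorosuccinimide (CH2Cl2, −20 °C) into tert-butyl[2-(chloromethyl)-5-methoxy-3-(methoxymethoxy)phenoxy]dimethylsilane F1, used crude. Acid 7 is coupled through its pivaloyl mixed anhydride (t-BuCOCl, Et3N; then the lithium salt of (4S)-4-benzyl-1,3-oxazolidin-2-one) to methyl 5-[(4S)-4-benzyl-2-oxo-1,3-oxazolidin-3-yl]-5-oxopentanoate F2. Its sodium (Z)-enolate (NaN(SiMe3)2, THF, −78 °C) is alkylated by F1 on the face opposite to the benzyl group, which should give methyl (4R)-5-[(4S)-4-benzyl-2-oxo-1,3-oxazolidin-3-yl]-4-{[2-{[tert-butyl(dimethyl)silyl]oxy}-4-methoxy-6-(methoxymethoxy)phenyl]methyl}-5-oxopentanoate F3. n-Bu4NF (THF, −20 °C) removes the silyl group and the phenoxide closes onto the exocyclic imide carbonyl, expelling the auxiliary. The route is rejoined at lactone 10.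

**Step 15.** What may go wrong: slow aryl transfer to the electron-rich, 5,7,8-trisubstituted chromone while the electron-rich, ortho-substituted boronic acid protodeboronates, or eroded face selectivity. The fallback uses a stoichiometric aryl donor without catalyst control, followed by separation of diastereomers. It sets out from chromone 18 and aryl bromide 20. Bromide 20 and Mg (THF) give [2-methoxy-4-{[tri(propan-2-yl)silyl]oxy}phenyl]magnesium bromide F4 (4 equiv, one consumed by the tertiary alcohol). F4 adds 1,4 to 18 with CuBr·SMe2 (cat.) and Me3SiCl (THF, −40 °C) to give 8-[(2R)-5-hydroxy-5-methyl-2-(prop-1-en-2-yl)hexyl]-5-methoxy-2-(2-methoxy-4-{[tri(propan-2-yl)silyl]oxy}phenyl)-7-{[tri(propan-2-yl)silyl]oxy}-4-[(trimethylsilyl)oxy]-2H-chromene F5 as both C2 epimers. Aqueous citric acid work-up hydrolyses the silyl enol ether to 23 and its (2R)-epimer F6, which are diastereomers because of the fixed side-chain centre and are to be separated by preparative HPLC. F6 is recycled by equilibration through reversible ring opening (cat. DBU, toluene). The route is rejoined at 23.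

**Step 11.** What may go wrong: incomplete or misdirected deprotonation in the presence of the lithium alkoxide (lateral lithiation of the benzylic CH2 or metalation next to the silyl ether). The fallback replaces chelation-directed by halogen-directed metalation. It sets out from 14, which is brominated with N-bromosuccinimide (MeCN, −40 °C) at the ring position flanked by OMe and OMOM; the other free position is screened by the triisopropylsilyl ether, and the electron-rich arene should react far faster than the isopropenyl group. This gives (5R)-5-{[3-bromo-4-methoxy-2-(methoxymethoxy)-6-{[tri(propan-2-yl)silyl]oxy}phenyl]methyl}-2,6-dimethylhept-6-en-2-ol F7. t-BuLi (3.1 equiv, THF, −78 °C) forms the alkoxide and exchanges bromine for lithium, which gives 15 site-specifically. The route is rejoined at 15 and continues with the acylation of step 11.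

## Further compounds

F1 | step 6 | tert-butyl[2-(chloromethyl)-5-methoxy-3-(methoxymethoxy)phenoxy]dimethylsilane | ClCc1c(O[Si](C)(C)C(C)(C)C)cc(OC)cc1OCOC
F2 | step 6 | methyl 5-[(4S)-4-benzyl-2-oxo-1,3-oxazolidin-3-yl]-5-oxopentanoate | COC(=O)CCCC(=O)N1[C@@H](Cc2ccccc2)COC1=O
F3 | step 6 | methyl (4R)-5-[(4S)-4-benzyl-2-oxo-1,3-oxazolidin-3-yl]-4-{[2-{[tert-butyl(dimethyl)silyl]oxy}-4-methoxy-6-(methoxymethoxy)phenyl]methyl}-5-oxopentanoate | O=C([C@H](CCC(=O)OC)Cc1c(O[Si](C)(C)C(C)(C)C)cc(OC)cc1OCOC)N1[C@@H](Cc2ccccc2)COC1=O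
F4 | step 15 | [2-methoxy-4-{[tri(propan-2-yl)silyl]oxy}phenyl]magnesium bromide | COc1cc(O[Si](C(C)C)(C(C)C)C(C)C)ccc1[Mg]Br
F5 | step 15 | 8-[(2R)-5-hydroxy-5-methyl-2-(prop-1-en-2-yl)hexyl]-5-methoxy-2-(2-methoxy-4-{[tri(propan-2-yl)silyl]oxy}phenyl)-7-{[tri(propan-2-yl)silyl]oxy}-4-[(trimethylsilyl)oxy]-2H-chromene (both C2 epimers) | C=C(C)[C@H](CCC(C)(C)O)Cc1c(O[Si](C(C)C)(C(C)C)C(C)C)cc(OC)c2c1OC(c1ccc(O[Si](C(C)C)(C(C)C)C(C)C)cc1OC)C=C2O[Si](C)(C)C
F6 | step 15 | (2R)-8-[(2R)-5-hydroxy-5-methyl-2-(prop-1-en-2-yl)hexyl]-5-methoxy-2-(2-methoxy-4-{[tri(propan-2-yl)silyl]oxy}phenyl)-7-{[tri(propan-2-yl)silyl]oxy}-2,3-dihydro-4H-chromen-4-one | C=C(C)[C@H](CCC(C)(C)O)Cc1c(O[Si](C(C)C)(C(C)C)C(C)C)cc(OC)c2c1O[C@@H](c1ccc(O[Si](C(C)C)(C(C)C)C(C)C)cc1OC)CC2=O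
F7 | step 11 | (5R)-5-{[3-bromo-4-methoxy-2-(methoxymethoxy)-6-{[tri(propan-2-yl)silyl]oxy}phenyl]methyl}-2,6-dimethylhept-6-en-2-ol | C=C(C)[C@H](CCC(C)(C)O)Cc1c(O[Si](C(C)C)(C(C)C)C(C)C)cc(OC)c(Br)c1OCOC
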